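Two questions stand on this flask: how the starting rate answers to the catalyst charge, and how far amber gets in its time.

| flask | substrate | free catalyst | product | time |
|---|---|---|---|---|
| red | 250 mM | 5.00 mM |  |  |
| grey | 250 mM | 7.50 mM |  |  |
| teal | 250 mM | 5.00 mM | 75.0 mM |  |
| amber | 250 mM | 10.0 mM |  | 4.8 min |

| red run: time / min | red run: [product] / mM | grey run: time / min | grey run: [product] / mM | teal run: time / min | teal run: [product] / mM |
|---|---|---|---|---|---|
| 0.96 | 15.6 | 0.96 | 22.3 | 0.96 | 132.3 |
| 1.9 | 36.2 | 1.9 | 57.6 | 1.9 | 195.0 |
| 2.9 | 67.7 | 2.9 | 100.5 | 2.9 | 249.6 |
| 3.8 | 103.7 | 3.8 | 142.9 | 3.8 | 283.2 |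
| 4.8 | 146.0 | 4.8 | 180.9 | 4.8 | 302.2 |

(standard deviation of a reading: 0.8 mM)

- reaction order in [free catalyst] at the outset, round the charge of the red run, defined at two percent of the substrate turned into product
- product in the amber run at 4.8 min, as a share of the substrate charged

- Overall: substrate -> product, with free catalyst as catalyst.
- Constant volume, constant temperature.
- A reading of a species includes what of it is bound.
- An order is taken over about fifteen percent of the charge, up and down.

1. Red speeds up as product builds, which is autocatalysis, so I take the rate per unit of substrate S as a + k_P·P, where a is the catalyst route and P is the product. I reckon the product term and leave the rest to a.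

2. The first and last intervals of the red run give the product pull k_P, the gain in rate per unit of substrate for each unit of product: 2.31 M⁻¹ min⁻¹. This is a reading. The first interval then leaves a = 0.0490 min⁻¹ in the red run.

3. Two extreme versions can be solved in the head. With the product route struck out, the order is 1; with the catalyst route struck out, it is 0. At 5.00 mM of product in the red run, the product term is 0.0115 min⁻¹, less than a. The catalyst route therefore holds a share of 0.809, and this share is my order.

4. For amber I double a, to 0.0981 min⁻¹. The catalyst route by itself reaches 37.5%. With both routes, the integrated form gives 78.2%.

5. The forecast gives 0.83 (0.7 to 1) and 80.5% (76% to 85%), on the ground that “the two routes look additive”. Its amber figure is higher than mine.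

    free catalyst + substrate ⇌ catalyst-substrate complex, settled at all times (66.80 M⁻¹)
    catalyst-substrate complex + substrate ⇌ doubly bound catalyst, settled at all times (9.340 M⁻¹)
    doubly bound catalyst → product + catalyst-substrate complex (4.482 min⁻¹)
    substrate + product → 2 product (2.268 M⁻¹ min⁻¹)
    free catalyst + impurity → spent catalyst

The flask gives an order of 1.1 and 80.5% in amber, and that order stands above the 1 of the extreme with the product route struck out. In the red run the impurity takes 1.31 mM of the 5.00 mM of free catalyst at once, leaving 3.69 mM to share among free catalyst, catalyst-substrate complex and doubly bound catalyst, and my catalyst share times the charge over that remainder comes to 1.10. In the teal run, once 5.00 mM of product has been made, k_P times the extra 75.0 mM of product and the 245 mM of substrate gives 42.4 mM min⁻¹ of added rate, and the teal rate stands 40.6 mM min⁻¹ above that of the red run at the same amount made.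

The earlier runs and the new flask were computed with constants of no real substance; scatter was added.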